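The interflavan bond C4–C8' is made late by adding the C8 organometallic of benzylated (−)-epiafzelechin to a (2S)-flavanone; dehydration and hydrogenation anti to the C2 aryl group then give the 2,4-cis flavan. Everything rests on one anionic [3+3] annulation that builds ring C: the enolate of 4'-benzyloxyacetophenone is C-acylated by an ortho-fluoroaroyl donor (C3–C4) and the diketonate oxygen displaces fluoride (O1–C8a), giving the flavone. It exploits the O1–C2–C3 unit as an O,C-bisnucleophile and the ortho pair C4/C8a of ring A as a bis-electrophile, the C4 carbonyl activating C8a–F. The precursor is an acyclic fluoro diketone. C2 is set by asymmetric hydrogenation of the flavone.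

Key step: step 1

Remark: (−)-epiafzelechin, 4-(benzyloxy)-2-fluorobenzoic acid and 4'-benzyloxyacetophenone are taken as purchasable; the ligand antipodes named for step 2 and its fallback are assigned by analogy and would be exchanged if the sense of induction proved opposite.

Step 1
Reactants: 1 4-(benzyloxy)-2-fluorobenzoic acid; 2 1-[4-(benzyloxy)phenyl]ethan-1-one
Product: 5 7-(benzyloxy)-2-[4-(benzyloxy)phenyl]-4H-chromen-4-one, via acyl imidazole 3 (not isolated), via 1,3-diketone 4 (not isolated)
Conditions: 1, CDI, THF, rt; added to 2, LiN(SiMe3)2 (2.2 equiv), THF, −78 °C → rt; then DMF, 110 °C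
Reagents that add atoms: none
Why: The acid is activated as acyl imidazole 3, which acylates the lithium enolate of 2 at carbon (Claisen-type acylation, C3–C4) to give the chelated enolate of diketone 4; on heating in DMF the enolate oxygen on C2 adds to the fluorine-bearing carbon C8a, the Meisenheimer adduct being stabilised through C4a by the C4 carbonyl, and loss of fluoride gives the pyranone (O1–C8a). The closest known reaction type is the acylation/intramolecular SNAr route from ortho-halobenzoyl derivatives to chromones, flavones and 4-quinolones. Ring C closes as a six-membered addition–elimination at an sp2 carbon (6-exo-trig with respect to the C8=C8a bond), and a four-membered closure through C3 or the C4 oxygen cannot compete. No stereocentre is formed, the product being a planar flavone. The step needs C- over O-acylation, which the acyl imidazole and the excess base should secure by funnelling any enol ester to the thermodynamically favoured diketonate, and displacement of fluoride only, which its ortho relation to the carbonyl secures while the benzyl ethers stay inert.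

Step 2
Reactants: 5 7-(benzyloxy)-2-[4-(benzyloxy)phenyl]-4H-chromen-4-one
Product: 7 (2S)-7-(benzyloxy)-2-[4-(benzyloxy)phenyl]chroman-4-one, via crude (2S)-flavan-4-ol 6 (not isolated)
Conditions: H2 (100 bar), Ru(cod)(2-methylallyl)2 (5 mol%), (R,R)-SINpEt·HBF4 [1,3-bis(1-(naphthalen-1-yl)ethyl)imidazolinium tetrafluoroborate] (10 mol%), KOt-Bu (15 mol%), toluene/n-hexane, rt; filtered; then Dess–Martin periodinane, CH2Cl2, rt
Reagents that add atoms: none
Why: Asymmetric hydrogenation of the C2=C3 bond of flavones with chiral ruthenium N-heterocyclic carbene catalysts is a known reaction type in which the catalyst selects the face of the pyranone that receives hydrogen and so sets C2 (ligand antipode chosen for 2S), and Dess–Martin oxidation returns the over-reduced flavan-4-ol 6 to the ketone without touching C2 or the benzyl ethers.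

Step 3
Reactants: 8 (−)-epiafzelechin, (2R,3R)-2-(4-hydroxyphenyl)chromane-3,5,7-triol
Product: 9 (2R,3R)-3,5,7-tris(benzyloxy)-2-[4-(benzyloxy)phenyl]chromane
Conditions: NaH (5 equiv), BnBr (5 equiv), n-Bu4NI (cat.), DMF, 0 °C → rt
Reagents that add atoms: benzyl bromide, BrCc1ccccc1
Why: Williamson etherification benzylates the three phenoxides and then the C3 alkoxide; no stereocentre is involved and the cold aprotic medium should avoid epimerisation at C2.

Step 4
Reactants: 9 (2R,3R)-3,5,7-tris(benzyloxy)-2-[4-(benzyloxy)phenyl]chromane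
Product: 10 (2R,3R)-3,5,7-tris(benzyloxy)-2-[4-(benzyloxy)phenyl]-8-bromochromane
Conditions: NBS (1.0 equiv), CH2Cl2, −78 °C → 0 °C
Reagents that add atoms: N-bromosuccinimide, O=C1CCC(=O)N1Br
Why: Electrophilic aromatic bromination of the phloroglucinol-type ring A, where C8 of 5,7-di-O-benzyl flavan-3-ols is the most nucleophilic position, installs the handle for metalation without touching the less activated ring B or the benzyl groups.

Step 5
Reactants: 10 (2R,3R)-3,5,7-tris(benzyloxy)-2-[4-(benzyloxy)phenyl]-8-bromochromane; 7 (2S)-7-(benzyloxy)-2-[4-(benzyloxy)phenyl]chroman-4-one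
Product: 13 (2S)-7-(benzyloxy)-2-[4-(benzyloxy)phenyl]-4-{(2R,3R)-3,5,7-tris(benzyloxy)-2-[4-(benzyloxy)phenyl]chroman-8-yl}chroman-4-ol (either C4 epimer), via aryllithium 11 (not isolated), via arylcerium dichloride 12 (not isolated)
Conditions: 10, n-BuLi, THF, −78 °C; anhydrous CeCl3, THF, −78 °C; then 7, −78 → −40 °C; aq. NH4Cl, cold
Reagents that add atoms: none
Why: Bromine–lithium exchange and transmetalation to the weakly basic organocerium give a 1,2-addition to the C4 ketone (organocerium carbonyl addition) that should outrun enolisation and retro-oxa-Michael opening of ring C; the new carbinol centre needs no control because step 6 removes it.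

Step 6
Reactants: 13 the tertiary 4-aryl flavan-4-ol
Product: 14 (2R,3R)-3,5,7-tris(benzyloxy)-2-[4-(benzyloxy)phenyl]-8-{(2S)-7-(benzyloxy)-2-[4-(benzyloxy)phenyl]-2H-chromen-4-yl}chromane
Conditions: Burgess reagent (MeO2C–N(−)–SO2–N(+)Et3), THF, rt → 40 °C, dark
Reagents that add atoms: none
Why: Burgess dehydration (syn elimination through the sulfamate, helped by the doubly benzylic character of C4) can only remove a C3 hydrogen and runs under neutral conditions that should not ionise the allylic, benzylic C2–O1 bond, so C2 is kept.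

Step 7
Reactants: 14 the hexa-O-benzyl 4-aryl flav-3-ene
Product: 15 (2R,3R)-8-[(2S,4S)-7-hydroxy-2-(4-hydroxyphenyl)chroman-4-yl]-2-(4-hydroxyphenyl)chromane-3,5,7-triol (CNP0254623.1)
Conditions: H2 (1–3 bar), Pd(OH)2/C, THF/MeOH, rt
Reagents that add atoms: none
Why: Heterogeneous hydrogenation adds hydrogen syn to C3=C4 from the face opposite the C2 aryl group, which sets C4 as S with the two aryl groups cis (substrate control by C2), while the six benzyl ethers are cleaved by hydrogenolysis in the same operation.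

Compound list
1 | 4-(benzyloxy)-2-fluorobenzoic acid | OC(=O)c1ccc(OCc2ccccc2)cc1F | starting material
2 | 1-[4-(benzyloxy)phenyl]ethan-1-one | CC(=O)c1ccc(OCc2ccccc2)cc1 | starting material
3 | [4-(benzyloxy)-2-fluorophenyl](1H-imidazol-1-yl)methanone | O=C(c1ccc(OCc2ccccc2)cc1F)n1ccnc1 | intermediate
4 | 1-[4-(benzyloxy)-2-fluorophenyl]-3-[4-(benzyloxy)phenyl]propane-1,3-dione | O=C(CC(=O)c1ccc(OCc2ccccc2)cc1)c1ccc(OCc2ccccc2)cc1F | intermediate
5 | 7-(benzyloxy)-2-[4-(benzyloxy)phenyl]-4H-chromen-4-one | O=c1cc(-c2ccc(OCc3ccccc3)cc2)oc2cc(OCc3ccccc3)ccc12 | intermediate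
6 | (2S)-7-(benzyloxy)-2-[4-(benzyloxy)phenyl]chroman-4-ol (C4 epimers) | OC1C[C@@H](c2ccc(OCc3ccccc3)cc2)Oc2cc(OCc3ccccc3)ccc12 | intermediate
7 | (2S)-7-(benzyloxy)-2-[4-(benzyloxy)phenyl]chroman-4-one | O=C1C[C@@H](c2ccc(OCc3ccccc3)cc2)Oc2cc(OCc3ccccc3)ccc12 | intermediate
8 | (−)-epiafzelechin, (2R,3R)-2-(4-hydroxyphenyl)chromane-3,5,7-triol | Oc1cc(O)c2c(c1)O[C@H](c1ccc(O)cc1)[C@H](O)C2 | starting material
9 | (2R,3R)-3,5,7-tris(benzyloxy)-2-[4-(benzyloxy)phenyl]chromane | c1c(OCc2ccccc2)cc(OCc2ccccc2)c2c1O[C@H](c1ccc(OCc3ccccc3)cc1)[C@H](OCc1ccccc1)C2 | intermediate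
10 | (2R,3R)-3,5,7-tris(benzyloxy)-2-[4-(benzyloxy)phenyl]-8-bromochromane | Brc1c(OCc2ccccc2)cc(OCc2ccccc2)c2c1O[C@H](c1ccc(OCc3ccccc3)cc1)[C@H](OCc1ccccc1)C2 | intermediate
11 | 8-lithio derivative of 9 (aryllithium) | [Li]c1c(OCc2ccccc2)cc(OCc2ccccc2)c2c1O[C@H](c1ccc(OCc3ccccc3)cc1)[C@H](OCc1ccccc1)C2 | intermediate
12 | 8-(dichlorocerio) derivative of 9 (arylcerium dichloride) | Cl[Ce](Cl)c1c(OCc2ccccc2)cc(OCc2ccccc2)c2c1O[C@H](c1ccc(OCc3ccccc3)cc1)[C@H](OCc1ccccc1)C2 | intermediate
13 | (2S)-7-(benzyloxy)-2-[4-(benzyloxy)phenyl]-4-{(2R,3R)-3,5,7-tris(benzyloxy)-2-[4-(benzyloxy)phenyl]chroman-8-yl}chroman-4-ol (either C4 epimer) | OC1(c2c(OCc3ccccc3)cc(OCc3ccccc3)c3c2O[C@H](c2ccc(OCc4ccccc4)cc2)[C@H](OCc2ccccc2)C3)C[C@@H](c2ccc(OCc3ccccc3)cc2)Oc2cc(OCc3ccccc3)ccc21 | intermediate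
14 | (2R,3R)-3,5,7-tris(benzyloxy)-2-[4-(benzyloxy)phenyl]-8-{(2S)-7-(benzyloxy)-2-[4-(benzyloxy)phenyl]-2H-chromen-4-yl}chromane | C1(c2c(OCc3ccccc3)cc(OCc3ccccc3)c3c2O[C@H](c2ccc(OCc4ccccc4)cc2)[C@H](OCc2ccccc2)C3)=C[C@@H](c2ccc(OCc3ccccc3)cc2)Oc2cc(OCc3ccccc3)ccc21 | intermediate
15 | (2R,3R)-8-[(2S,4S)-7-hydroxy-2-(4-hydroxyphenyl)chroman-4-yl]-2-(4-hydroxyphenyl)chromane-3,5,7-triol | Oc1ccc([C@@H]2C[C@H](c3c(O)cc(O)c4c3O[C@H](c3ccc(O)cc3)[C@H](O)C4)c3ccc(O)cc3O2)cc1 | target

Total step count: 7. Longest linear sequence: 5 steps (steps 1, 2, 5, 6, 7 from 1 and 2; equally steps 3, 4, 5, 6, 7 from 8).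

Steps most likely to fail

Step 5. The aryl-metal may deprotonate the flavanone at C3, and the enolate may open ring C by E1cB loss of the aryloxide, which destroys material and erodes C2. The addition itself is slowed by the two ortho substituents of the nucleophile and the electron-rich ketone. The fallback makes the C4–C8' bond by cross-coupling and sets out from 7 and 10. Ketone 7 is converted without an enolate (Tf2O, 2,6-di-tert-butyl-4-methylpyridine, CH2Cl2, 0 °C) into (2S)-7-(benzyloxy)-2-[4-(benzyloxy)phenyl]-2H-chromen-4-yl trifluoromethanesulfonate F1. Bromide 10 is lithiated as in step 5 and transmetalated with ZnCl2 to the arylzinc chloride F2. Negishi coupling of F1 and F2 (Pd2(dba)3, SPhos, THF, 50 °C) should give the flav-3-ene directly, so the fallback returns at 14 and bypasses 13 and step 6.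

Step 2. Facial discrimination or turnover may be insufficient on the electron-rich 7-alkoxyflavone, and arene rings may be partly saturated. The fallback sets out from 5. Conjugate reduction with LiBH(s-Bu)3 (THF, −78 °C) should give the racemic flavanone 7-(benzyloxy)-2-[4-(benzyloxy)phenyl]chroman-4-one F3. Kinetic resolution by asymmetric transfer hydrogenation (Cp*RhCl[(R,R)-TsDPEN], HCO2H/Et3N, EtOAc, rt) should reduce the 2R ketone to the separable (2R,4R)-7-(benzyloxy)-2-[4-(benzyloxy)phenyl]chroman-4-ol F4 and leave the 2S ketone, so the fallback returns at 7.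

Step 7. The allylic, benzylic C2–O1 bond may be hydrogenolysed before the hindered trisubstituted alkene is saturated, the alkene may be reduced incompletely, and the 2H-chromene 14 may lose C2 integrity by reversible electrocyclic ring opening before it is reduced. The fallback sets out from 13 and avoids the chromene. Ionic hydrogenation (Et3SiH, BF3·OEt2, CH2Cl2, −78 °C) ionises C4, and axial hydride delivery anti to the equatorial C2 aryl group should give the 2,4-cis product (2R,3R)-3,5,7-tris(benzyloxy)-2-[4-(benzyloxy)phenyl]-8-{(2S,4S)-7-(benzyloxy)-2-[4-(benzyloxy)phenyl]chroman-4-yl}chromane F5. Hydrogenolysis of F5 (H2, Pd(OH)2/C, THF/MeOH, rt) then returns to the route at 15.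

Further compounds
F1 | step 5 | (2S)-7-(benzyloxy)-2-[4-(benzyloxy)phenyl]-2H-chromen-4-yl trifluoromethanesulfonate | FC(F)(F)S(=O)(=O)OC1=C[C@@H](c2ccc(OCc3ccccc3)cc2)Oc2cc(OCc3ccccc3)ccc21
F2 | step 5 | 8-(chlorozincio) derivative of 9 (arylzinc chloride) | Cl[Zn]c1c(OCc2ccccc2)cc(OCc2ccccc2)c2c1O[C@H](c1ccc(OCc3ccccc3)cc1)[C@H](OCc1ccccc1)C2
F3 | step 2 | racemic 7-(benzyloxy)-2-[4-(benzyloxy)phenyl]chroman-4-one | O=C1CC(c2ccc(OCc3ccccc3)cc2)Oc2cc(OCc3ccccc3)ccc12
F4 | step 2 | (2R,4R)-7-(benzyloxy)-2-[4-(benzyloxy)phenyl]chroman-4-ol | O[C@@H]1C[C@H](c2ccc(OCc3ccccc3)cc2)Oc2cc(OCc3ccccc3)ccc12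
F5 | step 7 | (2R,3R)-3,5,7-tris(benzyloxy)-2-[4-(benzyloxy)phenyl]-8-{(2S,4S)-7-(benzyloxy)-2-[4-(benzyloxy)phenyl]chroman-4-yl}chromane | c1ccc(COc2ccc([C@@H]3C[C@H](c4c(OCc5ccccc5)cc(OCc5ccccc5)c5c4O[C@H](c4ccc(OCc6ccccc6)cc4)[C@H](OCc4ccccc4)C5)c4ccc(OCc5ccccc5)cc4O3)cc2)cc1
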